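## Structural features

The target, C22H22O4, is a pentacycle. A hydroquinone (ring A) is fused to a five-membered carbocycle (ring B) made of two arene carbons, a benzylic methine, a benzylic quaternary carbon and a central quaternary carbon. The same three sp3 carbons also belong to a methylcyclohexene (ring C). Rings B and C therefore form a benzobicyclo[3.2.1]octadiene: the benzylic carbons are the bridgeheads, the central quaternary carbon is the one-carbon bridge, and CH2–C(CH3)=CH is the three-carbon bridge. The two quaternary carbons are also tied through C(=O)–CH2 to a bridgehead methine (ring D, a six-membered 1,4-diketone ring). That methine, the bridging ketone, the central quaternary carbon, a CH2 and the isopropenyl-bearing methine form a cyclopentanone (ring E), so rings D and E are a bicyclo[3.2.1]octane-3,8-dione.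

Of the five stereocentres, the benzylic methine, the central quaternary carbon and the benzylic quaternary carbon are contiguous. The ring D/E bridgehead methine is adjacent to the isopropenyl methine, and the isopropenyl group sits on the face of ring E turned away from ring D, 1,3 to the central quaternary carbon.

The fragile groups are the hydroquinone (air oxidation), the isopropenyl and trisubstituted alkenes (acid) and the benzylic, allylic methine. The real difficulty is the pair of adjacent all-carbon quaternary centres, each of which is a bridge or bridgehead atom of both bicycles, together with the remote isopropenyl stereocentre.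

The key step exploits the bicyclo[3.2.1]octadiene of rings B and C. Its three-carbon bridge is an allyl unit oxidised at the central carbon, so the two bonds from the benzylic bridgeheads to that bridge can be made by adding an oxyallyl cation across C1 and C4 of a cyclopentadiene. C5 of that diene is the central quaternary carbon, and its C2–C3 bond later becomes the fusion bond of ring A.

## Logic of the disconnections

34 is traced to 32 by turning the two phenols into methyl ethers. No skeletal bond is cut. The reason is that the hydroquinone is the most easily oxidised group and would not survive enolate oxidation. The forward step must remove both methyl groups oxidatively without touching the alkenes or ketones, then reduce the quinone.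

32 is cut at the bond between the ring E bridgehead methine (alpha to the bridging ketone) and the CH2 alpha to the ring D ketone. This is the 2,3-bond of a 1,4-diketone, so it maps onto an oxidative enolate coupling. Ring D opens and one stereocentre disappears, leaving 31, an acetyl group and a cyclopentanone on adjacent quaternary carbons. Each ketone in 31 can enolise at one position only; the demand is that the intramolecular coupling beats intermolecular reaction.

31 goes back through 30 to 29 by protecting-group changes only (two dioxolanes, one aryl methyl ether, one aryl silane as placeholder for hydrogen). These are needed because the arene synthesis and the organometallic steps before it do not tolerate free ketones.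

29 is cut through ring A at three bonds: carbene carbon to alkyne carbon, alkyne carbon to the CO-derived carbon, and that carbon to the bridge CH. This leads to 26 and 27. Four of the six arene carbons then come from reagents and only the ring-fusion alkene has to pre-exist. The demand is an alkenyl carbene on the two-carbon bridge.

26 is cut at the bond between the bridge alkene carbon and the carbene carbon, giving 22 and 23. The alkenyl metal needed for this comes from a C–Cl bond. A plain CH=CH bridge could not be functionalised selectively next to the isopropenyl group, so the chlorine must be in place from the diene stage and stay inert until this point.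

22 is cut at the methyl–alkene bond, giving 21 and enol triflate 20, which comes from ketone 19. The ketone left by the cycloaddition marks the methyl-bearing carbon. The demand is enolisation toward the bridgehead CH and away from the quaternary bridgehead.

19 is cut at the two bonds from the bridgeheads to the three-carbon bridge, giving 16 and 17. This is the strategic cut: it reduces the bicyclo[3.2.1] core to a spiro cyclopentadiene and a three-carbon unit and creates both benzylic stereocentres. The demand is attack on one face of the diene. In 16 the substituted diene terminus is trans and the unsubstituted one cis to the isopropenyl group; in 19 the three-carbon bridge lies over the ring CH2 of the spiro cyclopentane. Both relationships were checked against the target and are the ones it requires.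

16 goes back to 15 (dioxolane from enol ether) and 15 is cut between diene C1 and the masked acetyl carbon, giving 13 and 14. The acetyl equivalent is thus introduced by cross-coupling and not by acylating a sensitive diene. The demand is selective reaction of the triflate next to the alkenyl chloride.

13 goes back through 12 to 11 without skeletal change. Both heteroatom handles of the diene come from the two carbonyls of a cyclopentane-1,3-dione. The demand is that sterics differentiate the two carbonyls: chlorine goes to the one remote from the spiro carbon, triflate to the one next to it.

11 is cut between the dione CH2 and the carbonyl next to the spiro carbon (Claisen), giving keto ester 10. The ring opens to a methyl ketone and an ester on the same quaternary carbon.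

10 goes back to 9 (methyl ketone from allyl) and 9 to 8 (ketal from ketone). The demand is oxidation of the allyl group in the presence of the isopropenyl group.

8 is cut at the isopropenyl–ring bond (conjugate addition), giving 6 and 7. The remote stereocentre is set by a chiral catalyst on an enone that already carries the quaternary centre, so the 1,3-relationship does not depend on weak substrate bias.

6 goes back to 3 by dehydrogenation, and 3 is cut at the allyl–quaternary carbon bond, giving 1 and 2. The quaternary centre is set by a chiral catalyst on an achiral substrate.

## Other disconnections considered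

Alternative 1: The cut is the bond between the benzylic methine and the central quaternary carbon, which opens rings B and C together. The precursor A1 is a spiro compound: the benzylic quaternary carbon joins a benzo-fused cycloheptadienol to a 2-prenylcyclohex-5-ene-1,4-dione. In the forward step, catalytic Sc(OTf)3 would ionise the benzylic, allylic alcohol and the enol of the dione would attack the cation to give the bridged ene-dione A2.
- In its favour: the closure is stereoconvergent, because the spiro carbon alone dictates how the carbinol carbon and the enolisable prenyl-bearing carbon can meet. Two rings and the quaternary–methine bond form in one catalytic step, and no protecting groups beyond the aryl methyl ethers are needed.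
- Against it here: the whole stereochemical burden sits on one spiro all-carbon quaternary centre in A1, which must be made enantioselectively next to an easily enolised ene-dione. The delocalised cation could also be captured at its allylic terminus or lost by elimination, and O-alkylation of the enol competes.
- Comparison: structurally it makes the one bond between the two most hindered carbons, whereas the chosen plan makes two less hindered bonds around them. Mechanistically it is a cation–enol alkylation against a cycloaddition with broad precedent. On step economy and on freedom from protecting groups Alternative 1 is the better plan; in the timing of ring A (present from the start) it is also better; in predictability of stereocontrol the two are about equal.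

Alternative 2: The cut is the bond between the benzylic quaternary carbon and the allylic CH2 of ring C, with ring D written as a phenol. The precursor A3 is a flat 9-substituted fluorenol carrying an allylic carbonate. With Pd2(dba)3 and PPh3 the π-allyl complex would be attacked by the phenolate through its ring-fusion ortho carbon, dearomatising the phenol to the bridged methoxy dienone A4.
- In its favour: A3 is an aromatic biaryl-type compound that cross-coupling can assemble quickly. The step is catalytic in zerovalent palladium, and because the fluorenyl C–H is acidic a chiral ligand could in principle control the absolute configuration dynamically. On these points it is the better plan.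
- Against it here: O-allylation and attack through the other ortho position compete. After the key step the central carbon is still an sp2 enol ether carbon, so the second quaternary centre, ring E and the isopropenyl stereocentre all remain to be made on a congested dienone.
- Comparison: it forms one ring, one bond and one stereocentre, against one ring, two bonds and two stereocentres for the chosen key step. The front end is shorter than in the chosen plan, the back end probably not.

Alternative 3: The cut is the bond between the isopropenyl methine and the ring D/E bridgehead methine. The substrate is A2, the product of Alternative 1. Me2AlCl would activate the ene-dione and the prenyl alkene would attack the enone β-carbon in a conjugate ene reaction, giving A5, the target bis(methyl ether), which is the same structure as 32.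
- In its favour: ring E, two stereocentres and the isopropenyl group arise in one step with no added atoms, and the prenyl group can only reach the ene-dione from the face on which it is held. Combined with Alternative 1 this gives a very short route, clearly better in step and atom economy than the chosen plan, which spends several steps on the same features.
- Against it here: the ene-dione has two electrophilic alkene carbons, and the exo or endo placement of the isopropenyl group depends on the ene transition state, not on a catalyst. The Lewis acid may also start cationic side reactions at the electron-rich arene or the trisubstituted alkene.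
- Comparison: the chosen plan sets the isopropenyl centre early under catalyst control and closes ring D last; Alternative 3 closes ring E last under substrate control. The two plans meet at the same dimethyl ether and share the final operation, so they are equal from that point on.

Key step: step 11

Assumption (remark on the chemistry): the diene carries one added substituent, a chlorine on C3, which leaves the carbon skeletons of the key-step partners unchanged and serves as the latent alkenyl metal for ring A; the configurations of 16 and 19 as drawn needed no correction; and the enantiomer of the ligand that gives the drawn configuration is used in step 1.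

## Route

Step 1
Reactants: 1 methyl 2-oxocyclopentane-1-carboxylate; 2 allyl acetate
Product: 3 methyl (1R)-2-oxo-1-(prop-2-en-1-yl)cyclopentane-1-carboxylate
Conditions: [Pd(C3H5)Cl]2 (1 mol%), DACH-phenyl Trost ligand (3 mol%, one antipode, selected for (1R)-3), 1,1,3,3-tetramethylguanidine, toluene, 0 °C
Reagents that add atoms: none
Why: Tsuji–Trost asymmetric allylic alkylation of a cyclic β-keto ester; the enolate attacks the π-allyl complex of divalent palladium inside the chiral pocket of the ligand, which selects one enolate face and sets the quaternary carbon.

Step 2
Reactants: 3 methyl (1R)-2-oxo-1-(prop-2-en-1-yl)cyclopentane-1-carboxylate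
Product: 6 methyl (1S)-2-oxo-1-(prop-2-en-1-yl)cyclopent-3-ene-1-carboxylate, via α-phenylselanyl ketone 4 (not isolated), via selenoxide 5 (not isolated)
Conditions: LiN(iPr)2, THF, −78 °C; PhSeBr; then 30% H2O2, pyridine, CH2Cl2, 0 °C to rt
Reagents that add atoms: none
Why: C1 is quaternary, so the ketone enolises only at C3; selenenylation, oxidation and syn-elimination of the selenoxide (selenoxide elimination) install the C3=C4 bond without touching the quaternary centre or the allyl group (the descriptor changes from R to S only through the priority rules).

Step 3
Reactants: 6 methyl (1S)-2-oxo-1-(prop-2-en-1-yl)cyclopent-3-ene-1-carboxylate; 7 potassium trifluoro(prop-1-en-2-yl)borate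
Product: 8 methyl (1S,4S)-2-oxo-4-(prop-1-en-2-yl)-1-(prop-2-en-1-yl)cyclopentane-1-carboxylate
Conditions: [Rh(cod)2]BF4 (3 mol%), (S)-BINAP (3.3 mol%), toluene/H2O 10:1, 100 °C
Reagents that add atoms: none
Why: Hayashi–Miyaura rhodium-catalysed asymmetric 1,4-addition; by analogy with 3-substituted cyclopentanones (S)-BINAP should deliver the isopropenyl group to the face that gives (4S), cis to the allyl group, under catalyst control. Any (1R) material carried from step 1 becomes a separable diastereomer, so 8 should be enantiomerically purer than 3.

Step 4
Reactants: 8 methyl (1S,4S)-2-oxo-4-(prop-1-en-2-yl)-1-(prop-2-en-1-yl)cyclopentane-1-carboxylate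
Product: 9 methyl (6S,8S)-8-(prop-1-en-2-yl)-6-(prop-2-en-1-yl)-1,4-dioxaspiro[4.4]nonane-6-carboxylate
Conditions: Me3SiOCH2CH2OSiMe3, Me3SiOTf (cat.), CH2Cl2, −78 to −20 °C
Reagents that add atoms: 1,2-bis(trimethylsilyloxy)ethane, C[Si](C)(C)OCCO[Si](C)(C)C
Why: Noyori ketalisation (aprotic, low temperature) converts the only ketone into the dioxolane without acid-induced migration of the isopropenyl double bond; the ester is inert.

Step 5
Reactants: 9 methyl (6S,8S)-8-(prop-1-en-2-yl)-6-(prop-2-en-1-yl)-1,4-dioxaspiro[4.4]nonane-6-carboxylate
Product: 10 methyl (6R,8S)-6-(2-oxopropyl)-8-(prop-1-en-2-yl)-1,4-dioxaspiro[4.4]nonane-6-carboxylate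
Conditions: PdCl2 (10 mol%), CuCl, O2 (1 atm), DMF/H2O 7:1, rt
Reagents that add atoms: water, O
Why: Wacker–Tsuji oxidation; Markovnikov hydroxypalladation of the monosubstituted allyl group gives the methyl ketone, whereas the 1,1-disubstituted isopropenyl group cannot give a ketone and reacts far more slowly.

Step 6
Reactants: 10 methyl (6R,8S)-6-(2-oxopropyl)-8-(prop-1-en-2-yl)-1,4-dioxaspiro[4.4]nonane-6-carboxylate
Product: 11 spiro cyclopentane-1,3-dione mono-ketal
Conditions: KOtBu, THF, 0 °C to rt; then cold dilute HCl to pH 4
Reagents that add atoms: none
Why: Intramolecular Claisen (Dieckmann-type) condensation; the methyl ketone enolate attacks the ester through a five-membered transition state and the equilibrium is pulled by deprotonation of the 1,3-dione. The spiro carbon bears no hydrogen, so its configuration is kept.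

Step 7
Reactants: 11 spiro cyclopentane-1,3-dione mono-ketal
Product: 12 spiro 3-chlorocyclopent-2-en-1-one
Conditions: Ph3PCl2, Et3N, CH2Cl2, 0 °C to rt
Reagents that add atoms: dichlorotriphenylphosphorane, ClP(Cl)(c1ccccc1)(c1ccccc1)c1ccccc1
Why: Conversion of a cyclic 1,3-dione into a β-chloro enone by O-phosphonium activation and addition–elimination of chloride; the reagent should engage the oxygen remote from the spiro carbon, so chlorine ends on the unhindered carbon and the carbonyl stays next to the spiro carbon.

Step 8
Reactants: 12 spiro 3-chlorocyclopent-2-en-1-one
Product: 13 spiro 3-chlorocyclopenta-1,3-dien-1-yl triflate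
Conditions: KN(SiMe3)2, THF, −78 °C; PhNTf2, −78 to 0 °C
Reagents that add atoms: N-phenylbis(trifluoromethanesulfonimide), O=S(=O)(N(c1ccccc1)S(=O)(=O)C(F)(F)F)C(F)(F)F
Why: The spiro carbon blocks α′-enolisation, so the hindered amide removes a γ-hydrogen and the extended dienolate is O-sulfonylated (enol triflate formation); the 5,5-disubstitution suppresses hydrogen shifts and dimerisation of the diene.

Step 9
Reactants: 13 spiro 3-chlorocyclopenta-1,3-dien-1-yl triflate; 14 tributyl(1-ethoxyethenyl)stannane
Product: 15 spiro 3-chloro-1-(1-ethoxyethenyl)cyclopenta-1,3-diene
Conditions: Pd(PPh3)4 (5 mol%), LiCl, THF, 65 °C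
Reagents that add atoms: none
Why: Stille coupling; with PPh3 ligands, oxidative addition of zerovalent palladium into the C–OTf bond is much faster than into the alkenyl C–Cl bond, so only the triflate is exchanged for the acetyl-equivalent enol ether.

Step 10
Reactants: 15 spiro 3-chloro-1-(1-ethoxyethenyl)cyclopenta-1,3-diene
Product: 16 chloro diene bis-ketal (key-step precursor)
Conditions: HOCH2CH2OH, pyridinium p-toluenesulfonate (cat.), CH2Cl2, rt
Reagents that add atoms: ethane-1,2-diol, OCCO
Why: Acid-catalysed addition of the diol to the enol ether with exchange of ethanol (transacetalisation) gives the dioxolane directly, without passing through the electron-poor acetyl diene; the alkenyl chloride and the ring dioxolane are inert.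

Step 11
Reactants: 16 chloro diene bis-ketal (key-step precursor); 17 1,1,3,3-tetrabromopropan-2-one
Product: 19 chloro bicyclo[3.2.1]octenone bis-ketal (key-step product), via dibromo ketone 18 (not isolated)
Conditions: Zn–Cu couple, B(OEt)3, THF, −10 °C to rt; then Zn–Cu couple, NH4Cl, MeOH, rt
Reagents that add atoms: none
Why: Zinc reduces 17 to a zinc-bound 1,3-dibromo-2-oxyallyl cation, which adds across C1 and C4 of the cyclopentadiene of 16, either concertedly through a compact transition state or by attack at the unsubstituted terminus followed by fast collapse of the allyl cation–zinc enolate pair onto the substituted terminus, to give 18; the second zinc treatment replaces both bromines by hydrogen. The closest known reaction type is the (4+3) cycloaddition of oxyallyl cations from polybromo ketones with cyclopentadienes and furans, including 1-substituted and 5,5-disubstituted ones. One ring is closed, the seven-membered ring of the bicyclo[3.2.1]octenone, by a two-bond annulation of a three-carbon cation onto the 1,4-termini of an s-cis diene held in a five-membered ring. The two new stereocentres are the bridgeheads: suprafacial addition ties them to each other, and their sense relative to the spiro carbon is set by the face of approach. The cation should come over the ring CH2 of the spiro cyclopentane and away from the dioxolane carbon with its two oxygens, which places the three-carbon bridge syn to that CH2 and the chloro-substituted two-carbon bridge syn to the masked ketone, as rings B and D of the target require. Regiochemistry is not an issue because the cation is symmetrical. The chemoselectivity needed is reaction at the diene and not at the isopropenyl group or the ketals; it is secured by the much higher nucleophilicity of the cyclic diene and by B(OEt)3, which moderates ZnBr2, while the alkenyl chloride is inert to zinc.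

Step 12
Reactants: 19 chloro bicyclo[3.2.1]octenone bis-ketal (key-step product)
Product: 20 enol triflate (C3=C4)
Conditions: KN(SiMe3)2, THF, −78 °C; PhNTf2, −78 to 0 °C
Reagents that add atoms: N-phenylbis(trifluoromethanesulfonimide), O=S(=O)(N(c1ccccc1)S(=O)(=O)C(F)(F)F)C(F)(F)F
Why: Kinetic enolisation with the bulky amide should occur at C4, next to the bridgehead CH, and not at C2, which is flanked by the quaternary bridgehead and its dioxolane; O-sulfonylation then gives the enol triflate, with the alkenyl chloride and ketals untouched.

Step 13
Reactants: 20 enol triflate (C3=C4); 21 dimethylzinc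
Product: 22 chloro methyl diene bis-ketal
Conditions: Pd(PPh3)4 (5 mol%), THF, 0 to 45 °C
Reagents that add atoms: none
Why: Negishi coupling of an enol triflate; Pd(PPh3)4 does not insert into the unactivated alkenyl chloride under these conditions, so only the methyl-bearing alkene of ring C is formed.

Step 14
Reactants: 22 chloro methyl diene bis-ketal; 23 hexacarbonylchromium
Product: 26 methoxy alkenyl carbene pentacarbonylchromium complex, via alkenyllithium 24 (not isolated), via lithium acylchromate 25 (not isolated)
Conditions: Li powder, 4,4′-di-tert-butylbiphenyl (10 mol%), THF, −78 °C; Cr(CO)6, −78 to 0 °C; Me3OBF4, CH2Cl2, 0 °C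
Reagents that add atoms: trimethyloxonium tetrafluoroborate, C[O+](C)C.F[B-](F)(F)F
Why: Arene-catalysed reductive lithiation of the alkenyl chloride gives the bridge alkenyllithium without moving the double bond; addition to Cr(CO)6 and O-methylation of the acylmetalate is the standard Fischer carbene synthesis. Ketals and isolated alkenes are inert to these reagents.

Step 15
Reactants: 26 methoxy alkenyl carbene pentacarbonylchromium complex; 27 ethynyltrimethylsilane
Product: 29 silylated methoxyphenol bis-ketal, via tricarbonylchromium arene complex 28 (not isolated)
Conditions: THF, 55 °C; then air, Et2O, rt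
Reagents that add atoms: none
Why: Dötz benzannulation: alkyne insertion, CO insertion to an alkenylketene, 6π-electrocyclisation onto the bridge CH carbon and tautomerisation build ring A on the former two-carbon bridge. The silyl group should end ortho to OH, and either regiochemistry converges after step 19.

Step 16
Reactants: 29 silylated methoxyphenol bis-ketal
Product: 30 silylated dimethoxyarene bis-ketal
Conditions: K2CO3, MeI, acetone, 50 °C
Reagents that add atoms: iodomethane, CI
Why: Williamson O-methylation of the phenol; both oxygens of ring A are then methyl ethers, inert to strong base and to the one-electron oxidant of step 18.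

Step 17
Reactants: 30 silylated dimethoxyarene bis-ketal
Product: 31 acetyl cyclopentanone diketone
Conditions: CF3CO2H/H2O 9:1, CH2Cl2, 0 °C
Reagents that add atoms: water, O
Why: ipso-Protodesilylation of the electron-rich arylsilane (electrophilic aromatic substitution) and acid hydrolysis of both dioxolanes; low temperature and short contact are chosen to spare the isopropenyl group.

Step 18
Reactants: 31 acetyl cyclopentanone diketone
Product: 32 target bis(methyl ether)
Conditions: LiN(iPr)2 (2.2 equiv), THF, −78 °C; CuCl2 (2.2 equiv), DMF, −78 to 0 °C
Reagents that add atoms: none
Why: Intramolecular oxidative coupling of a lithium bis-enolate by divalent copper; each ketone has one enolisable position (the CH3 of the acetyl group, the CH2 of the cyclopentanone). The acetyl group sits over ring E, so the new bond can form only on that face, which fixes the bridgehead methine and closes ring D.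

Step 19
Reactants: 32 target bis(methyl ether)
Product: 34 target hydroquinone CNP0287617.1, via quinone 33 (not isolated)
Conditions: (NH4)2Ce(NO3)6 (2.5 equiv), MeCN/H2O, 0 °C; then Na2S2O4, EtOAc/H2O, rt
Reagents that add atoms: water, O
Why: Oxidative demethylation of the 1,4-dimethoxyarene by tetravalent cerium gives the quinone (its oxygens come from water), which dithionite reduces to the hydroquinone in the same work-up; alkenes and ketones are inert to both reagents.

## Compound list

1 | methyl 2-oxocyclopentane-1-carboxylate | COC(=O)C1CCCC1=O | starting material
2 | prop-2-en-1-yl acetate (allyl acetate) | C=CCOC(C)=O | starting material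
3 | methyl (1R)-2-oxo-1-(prop-2-en-1-yl)cyclopentane-1-carboxylate | C=CC[C@@]1(C(=O)OC)C(=O)CCC1 | intermediate
4 | methyl (1R)-2-oxo-3-(phenylselanyl)-1-(prop-2-en-1-yl)cyclopentane-1-carboxylate, both C3 epimers | C=CC[C@@]1(C(=O)OC)C(=O)C([Se]c2ccccc2)CC1 | intermediate
5 | methyl (1R)-3-(benzeneseleninyl)-2-oxo-1-(prop-2-en-1-yl)cyclopentane-1-carboxylate (selenoxide of 4) | C=CC[C@@]1(C(=O)OC)C(=O)C([Se](=O)c2ccccc2)CC1 | intermediate
6 | methyl (1S)-2-oxo-1-(prop-2-en-1-yl)cyclopent-3-ene-1-carboxylate | C=CC[C@@]1(C(=O)OC)C(=O)C=CC1 | intermediate
7 | potassium trifluoro(prop-1-en-2-yl)borate | [K+].CC(=C)[B-](F)(F)F | starting material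
8 | methyl (1S,4S)-2-oxo-4-(prop-1-en-2-yl)-1-(prop-2-en-1-yl)cyclopentane-1-carboxylate (allyl cis to isopropenyl) | C=CC[C@@]1(C(=O)OC)C(=O)C[C@@H](C(C)=C)C1 | intermediate
9 | methyl (6S,8S)-8-(prop-1-en-2-yl)-6-(prop-2-en-1-yl)-1,4-dioxaspiro[4.4]nonane-6-carboxylate | C=CC[C@@]1(C(=O)OC)C2(OCCO2)C[C@@H](C(C)=C)C1 | intermediate
10 | methyl (6R,8S)-6-(2-oxopropyl)-8-(prop-1-en-2-yl)-1,4-dioxaspiro[4.4]nonane-6-carboxylate | CC(=O)C[C@@]1(C(=O)OC)C2(OCCO2)C[C@@H](C(C)=C)C1 | intermediate
11 | cyclopentane-1,3-dione whose C4 is spiro carbon C6 of (8S)-8-(prop-1-en-2-yl)-1,4-dioxaspiro[4.4]nonane; dione C3 carbonyl trans and dione C5 methylene cis to the isopropenyl group | O=C1CC(=O)C[C@@]12C[C@H](C(C)=C)CC23OCCO3 | intermediate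
12 | 3-chlorocyclopent-2-en-1-one whose C5 is spiro carbon C6 of (8S)-8-(prop-1-en-2-yl)-1,4-dioxaspiro[4.4]nonane; C1 carbonyl trans and C4 methylene cis to the isopropenyl group | O=C1C=C(Cl)C[C@@]12C[C@H](C(C)=C)CC23OCCO3 | intermediate
13 | 3-chlorocyclopenta-1,3-dien-1-yl trifluoromethanesulfonate whose C5 is spiro carbon C6 of (8S)-8-(prop-1-en-2-yl)-1,4-dioxaspiro[4.4]nonane; diene C1 trans and C4 cis to the isopropenyl group | FC(F)(F)S(=O)(=O)OC1=CC(Cl)=C[C@@]12C[C@H](C(C)=C)CC23OCCO3 | intermediate
14 | tributyl(1-ethoxyethenyl)stannane | CCCC[Sn](CCCC)(CCCC)C(=C)OCC | starting material
15 | 3-chloro-1-(1-ethoxyethenyl)cyclopenta-1,3-diene, C5 spiro and configured as in 13 | CCOC(=C)C1=CC(Cl)=C[C@@]12C[C@H](C(C)=C)CC23OCCO3 | intermediate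
16 | 3-chloro-1-(2-methyl-1,3-dioxolan-2-yl)cyclopenta-1,3-diene whose C5 is spiro carbon C6 of (8S)-8-(prop-1-en-2-yl)-1,4-dioxaspiro[4.4]nonane; diene C1 trans and C4 cis to the isopropenyl group (key-step precursor) | CC1(OCCO1)C2=CC(Cl)=C[C@@]23C[C@H](C(C)=C)CC34OCCO4 | intermediate
17 | 1,1,3,3-tetrabromopropan-2-one | BrC(Br)C(=O)C(Br)Br | starting material
18 | 2,4-dibromo derivative of 19 (bromine epimers at C2 and C4) | CC1(OCCO1)[C@]23C(Br)C(=O)C(Br)[C@H](C(Cl)=C2)[C@@]35C[C@H](C(C)=C)CC56OCCO6 | intermediate
19 | 6-chloro-1-(2-methyl-1,3-dioxolan-2-yl)bicyclo[3.2.1]oct-6-en-3-one whose C8 is spiro carbon C6 of (8S)-8-(prop-1-en-2-yl)-1,4-dioxaspiro[4.4]nonane; C1 trans and C5 cis to the isopropenyl group, bridge C2–C4 on the side of the ring CH2 (C7) of the spiro ring, bridge C6=C7 on the side of its dioxolane carbon (key-step product) | CC1(OCCO1)[C@]23CC(=O)C[C@H](C(Cl)=C2)[C@@]35C[C@H](C(C)=C)CC56OCCO6 | intermediate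
20 | 3-(trifluoromethanesulfonyloxy)bicyclo[3.2.1]octa-3,6-diene analogue of 19 (enol triflate C3=C4) | CC1(OCCO1)[C@]23CC(OS(=O)(=O)C(F)(F)F)=C[C@H](C(Cl)=C2)[C@@]35C[C@H](C(C)=C)CC56OCCO6 | intermediate
21 | dimethylzinc | C[Zn]C | starting material
22 | 6-chloro-3-methylbicyclo[3.2.1]octa-3,6-diene analogue of 19 | CC1(OCCO1)[C@]23CC(C)=C[C@H](C(Cl)=C2)[C@@]35C[C@H](C(C)=C)CC56OCCO6 | intermediate
23 | hexacarbonylchromium | O=C=[Cr](=C=O)(=C=O)(=C=O)(=C=O)=C=O | starting material
24 | C6-lithio analogue of 22 (alkenyllithium) | CC1(OCCO1)[C@]23CC(C)=C[C@H](C([Li])=C2)[C@@]35C[C@H](C(C)=C)CC56OCCO6 | intermediate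
25 | lithium acyl(pentacarbonyl)chromate, acyl carbon on C6 of the skeleton of 22 | CC1(OCCO1)[C@]23CC(C)=C[C@H](C(C([O-])=[Cr](=C=O)(=C=O)(=C=O)(=C=O)=C=O)=C2)[C@@]35C[C@H](C(C)=C)CC56OCCO6.[Li+] | intermediate
26 | pentacarbonyl[methoxy(alkenyl)carbene]chromium, carbene carbon on C6 of the skeleton of 22 | CC1(OCCO1)[C@]23CC(C)=C[C@H](C(C(OC)=[Cr](=C=O)(=C=O)(=C=O)(=C=O)=C=O)=C2)[C@@]35C[C@H](C(C)=C)CC56OCCO6 | intermediate
27 | ethynyltrimethylsilane | C#C[Si](C)(C)C | starting material
28 | tricarbonylchromium η6-arene complex of 29 (written as two parts) | CC1(OCCO1)[C@]23CC(C)=C[C@H](c4c(OC)cc([Si](C)(C)C)c(O)c42)[C@@]35C[C@H](C(C)=C)CC56OCCO6.O=C=[Cr](=C=O)=C=O | intermediate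
29 | benzo-fused analogue of 22 in which C6 and C7 are the fusion carbons of ring A: OMe on the arene carbon next to the fusion carbon bonded to the bridgehead CH, OH on the arene carbon next to the other fusion carbon, SiMe3 ortho to OH | CC1(OCCO1)[C@]23CC(C)=C[C@H](c4c(OC)cc([Si](C)(C)C)c(O)c42)[C@@]35C[C@H](C(C)=C)CC56OCCO6 | intermediate
30 | O-methyl ether of 29 (1,4-dimethoxyarene with SiMe3) | CC1(OCCO1)[C@]23CC(C)=C[C@H](c4c(OC)cc([Si](C)(C)C)c(OC)c42)[C@@]35C[C@H](C(C)=C)CC56OCCO6 | intermediate
31 | diketone: rings A, B and C of 32 with an acetyl group on the benzylic quaternary carbon and the central quaternary carbon spiro to C2 of (4S)-4-(prop-1-en-2-yl)cyclopentan-1-one, carbonyl on the side of ring A | CC(=O)[C@]12CC(C)=C[C@H](c3c(OC)ccc(OC)c31)[C@@]24C[C@H](C(C)=C)CC4=O | intermediate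
32 | bis(methyl ether) of the target (rings A–E complete) | C=C(C)[C@H]1C[C@@]23C(=O)[C@@H]1CC(=O)[C@@]21CC(C)=C[C@@H]3c2c(OC)ccc(OC)c21 | intermediate
33 | ring A 1,4-benzoquinone corresponding to the target | C=C(C)[C@H]1C[C@@]23C(=O)[C@@H]1CC(=O)[C@@]21CC(C)=C[C@@H]3C2=C1C(=O)C=CC2=O | intermediate
34 | target hydroquinone CNP0287617.1 | C=C(C)[C@H]1C[C@@]23C(=O)[C@@H]1CC(=O)[C@@]21CC(C)=C[C@@H]3c2c(O)ccc(O)c21 | target

## Step count and least certain steps

Total step count: 19. Longest linear sequence: 19 steps (from 1; all other numbered reactants are commercial).

Step 11 (key step). The most likely failure is that the addition stalls after the first bond at the unsubstituted diene terminus, because closure onto the terminus that carries the dioxolanyl group and becomes quaternary is slow; the intermediate cation would then be lost by proton loss or by opening of the neighbouring ketal. Loss of facial control is the second risk. The fallback replaces the allyl cation by a rhodium carbenoid and sets out from 16. Methyl acetoacetate is converted by diazo transfer (4-acetamidobenzenesulfonyl azide, Et3N) into methyl 2-diazo-3-oxobutanoate F1, and this by tert-butyldimethylsilyl triflate and Et3N into methyl 2-diazo-3-[(tert-butyldimethylsilyl)oxy]but-3-enoate F2. Decomposition of F2 with Rh2(OAc)4 in the presence of 16 should cyclopropanate the less hindered diene double bond from the face away from the dioxolane, and the cis-divinylcyclopropane should undergo Cope rearrangement to the bicyclic silyl enol ether ester F3. Either regiochemistry of cyclopropanation converges later. Bu4NF buffered with AcOH would free the β-keto ester F4, and Krapcho decarboxylation (LiCl, wet DMSO, 130 °C) returns to the route at 19.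

Step 12. Enolisation may not discriminate well between the two α-methylene groups, since both are secondary and the bias is only steric. The fallback sets out from 19 and uses hydrazone geometry as the control element. Condensation with 2,4,6-triisopropylbenzenesulfonohydrazide gives the sulfonylhydrazone F5, in which the sulfonamide nitrogen should point away from the hindered side. BuLi (2.2 equiv, THF, −78 to 0 °C) then removes the syn α-hydrogen at C4 and, after loss of sulfinate and dinitrogen (Shapiro reaction), gives the C3 alkenyllithium F6. Methylation with MeI returns to the route at 22.

Step 17. Protonation of the isopropenyl group may compete with ipso-protonation of the arylsilane, leading to addition of acid or double bond migration. The fallback avoids the strong acid by changing the placeholder group and sets out from 26. Benzannulation with ethynyltributylstannane in place of 27 should give the stannylated methoxyphenol F7, whose aryl–tin bond is cleaved on silica gel to the methoxyphenol F8. Methylation (K2CO3, MeI) gives the dimethoxyarene bis-ketal F9, and 1 M HCl in THF at rt removes only the dioxolanes, returning to the route at 31.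

Step 18. Intermolecular coupling, chlorine transfer from CuCl2 to an enolate, or over-oxidation may win because the two enolate carbons must meet in a strained bicyclic transition state. The fallback replaces the one-electron coupling by a polar alkylation and sets out from 31. Me3SiOTf and Et3N give the bis(trimethylsilyl enol ether) F10. N-Bromosuccinimide (1 equiv, THF, −78 °C) brominates one enol ether much faster than it attacks the other alkenes and should give the bromomethyl ketone silyl enol ether F11; the regioisomeric bromide would lead to the same bond. Bu4NF then releases the remaining enolate, which displaces bromide intramolecularly and returns to the route at 32.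

## Further compounds

F1 | step 11 | methyl 2-diazo-3-oxobutanoate | COC(=O)C(=[N+]=[N-])C(C)=O
F2 | step 11 | methyl 2-diazo-3-[(tert-butyldimethylsilyl)oxy]but-3-enoate | COC(=O)C(=[N+]=[N-])C(=C)O[Si](C)(C)C(C)(C)C
F3 | step 11 | bicyclic silyl enol ether ester: 3-silyloxy-4-methoxycarbonyl-bicyclo[3.2.1]octa-3,6-diene analogue of 19 | CC1(OCCO1)[C@]23CC(O[Si](C)(C)C(C)(C)C)=C(C(=O)OC)[C@H](C(Cl)=C2)[C@@]35C[C@H](C(C)=C)CC56OCCO6
F4 | step 11 | β-keto ester: 4-methoxycarbonyl derivative of 19 (C4 epimers) | CC1(OCCO1)[C@]23CC(=O)C(C(=O)OC)[C@H](C(Cl)=C2)[C@@]35C[C@H](C(C)=C)CC56OCCO6
F5 | step 12 | 2,4,6-triisopropylbenzenesulfonylhydrazone of 19 | CC1(OCCO1)[C@]23CC(=NNS(=O)(=O)c4c(C(C)C)cc(C(C)C)cc4C(C)C)C[C@H](C(Cl)=C2)[C@@]35C[C@H](C(C)=C)CC56OCCO6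
F6 | step 12 | C3-lithio bicyclo[3.2.1]octa-3,6-diene (alkenyllithium from F5) | CC1(OCCO1)[C@]23CC([Li])=C[C@H](C(Cl)=C2)[C@@]35C[C@H](C(C)=C)CC56OCCO6
F7 | step 17 | tributylstannyl analogue of 29 (tin in place of silicon) | CC1(OCCO1)[C@]23CC(C)=C[C@H](c4c(OC)cc([Sn](CCCC)(CCCC)CCCC)c(O)c42)[C@@]35C[C@H](C(C)=C)CC56OCCO6
F8 | step 17 | methoxyphenol bis-ketal without silicon or tin | CC1(OCCO1)[C@]23CC(C)=C[C@H](c4c(OC)ccc(O)c42)[C@@]35C[C@H](C(C)=C)CC56OCCO6
F9 | step 17 | dimethoxyarene bis-ketal without silicon | CC1(OCCO1)[C@]23CC(C)=C[C@H](c4c(OC)ccc(OC)c42)[C@@]35C[C@H](C(C)=C)CC56OCCO6
F10 | step 18 | bis(trimethylsilyl enol ether) of 31 | C=C(O[Si](C)(C)C)[C@]12CC(C)=C[C@H](c3c(OC)ccc(OC)c31)[C@@]24C[C@H](C(C)=C)C=C4O[Si](C)(C)C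
F11 | step 18 | bromomethyl ketone with the ring trimethylsilyl enol ether intact | BrCC(=O)[C@]12CC(C)=C[C@H](c3c(OC)ccc(OC)c31)[C@@]24C[C@H](C(C)=C)C=C4O[Si](C)(C)C
A1 | alternative 1 | spiro benzocycloheptadienol 2-prenylcyclohex-5-ene-1,4-dione (carbinol and prenyl-bearing carbons unassigned) | CC(C)=CCC1C(=O)C=CC(=O)[C@@]12CC(C)=CC(O)c1c(OC)ccc(OC)c12
A2 | alternative 1 | prenylated bridged ene-dione (all rings except the cyclopentanone) | CC(C)=CC[C@@]23C(=O)C=CC(=O)[C@@]21CC(C)=C[C@@H]3c2c(OC)ccc(OC)c21
A3 | alternative 2 | 9-substituted trimethoxyfluorenol bearing the allylic methyl carbonate | COC(=O)OCC(C)=C[C@@H]1c2c(OC)ccc(OC)c2-c2c(O)ccc(OC)c12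
A4 | alternative 2 | bridged 4-methoxycyclohexa-2,4-dienone fused to the benzobicyclo[3.2.1]octadiene | COC1=C2[C@@H]3C=C(C)C[C@@]2(C(=O)C=C1)c1c(OC)ccc(OC)c13
A5 | alternative 3 | target bis(methyl ether) | C=C(C)[C@H]1C[C@@]23C(=O)[C@@H]1CC(=O)[C@@]21CC(C)=C[C@@H]3c2c(OC)ccc(OC)c21
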